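The feature exploited is the C4 carbonyl carbon lying between the two stereocentres C2 and C3: worn as a (4R)-carbinol beside a (Z)-C2=C3 alkene, it can steer oxygen to one alkene face and is afterwards returned to the ketone. The route therefore rests on disconnecting the chlorohydrin to a cis-2,3-epoxide. In one operation the key step forms the C2–O and C3–O bonds, closes the oxirane and sets both centres, while the C9=C10 alkene and furan rings A and B stay untouched. Its precursor is the complete skeleton, a (2Z,4R,6R,9E)-dienol ending in the 4-alkyl-2-(3-furylmethyl)furan, assembled from (R)-citronellic acid, a vinyl unit, a bromo-bis-furan and a propynyl Grignard reagent.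

Key step: step 11

Remark: (R)-citronellic acid is taken as a purchasable compound (one NaClO2 oxidation of (R)-citronellal would supply it otherwise); chain positions are numbered as in the target, C1 = CH3 on CHCl through C13 = CH2 on ring A (ring A = 2,4-disubstituted furan, ring B = 3-furyl).

**Step 1**
Reactants: 1 3-bromofuran; 2 4-bromofuran-2-carbaldehyde
Product: 4 racemic (4-bromofuran-2-yl)(furan-3-yl)methanol, via 3-furyllithium 3 (not isolated)
Conditions: n-BuLi, THF, −78 °C; then 2, −78 °C; aq. NH4Cl
Reagents that add atoms: none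
Why: Bromine–lithium exchange at −78 °C gives 3-furyllithium, whose 1,2-addition to the aldehyde (aryllithium addition) should outrun both exchange with the ring bromine of 2 and isomerisation to the 2-lithio species; the new carbinol centre is racemic and is removed in step 2.

**Step 2**
Reactants: 4 racemic (4-bromofuran-2-yl)(furan-3-yl)methanol
Product: 5 4-bromo-2-(furan-3-ylmethyl)furan
Conditions: Et3SiH (excess), TFA, CH2Cl2, −20 → 0 °C
Reagents that add atoms: none
Why: Ionic hydrogenation: TFA ionises the doubly heteroaryl-stabilised carbinol and the silane, kept in excess at low temperature, should trap the carbenium ion as the methylene before it can alkylate another furan, leaving the ring bromine in place.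

**Step 3**
Reactants: 6 (3R)-3,7-dimethyloct-6-enoic acid [(R)-citronellic acid]
Product: 8 (3R)-N-methoxy-N,3,7-trimethyloct-6-enamide, via acyl imidazolide 7 (not isolated)
Conditions: CDI, CH2Cl2, rt; then MeNH(OMe)·HCl, rt
Reagents that add atoms: N,O-dimethylhydroxylamine hydrochloride, CNOC.Cl
Why: Weinreb amide formation through the acyl imidazolide: the amide carries C4 at the carboxyl level through steps 4 to 7 and later gives the ynone in one step, and the C6 centre, β to the carbonyl, is not involved.

**Step 4**
Reactants: 8 (3R)-N-methoxy-N,3,7-trimethyloct-6-enamide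
Product: 10 (3R,6E)-8-hydroxy-N-methoxy-N,3,7-trimethyloct-6-enamide, via enal 9 (not isolated)
Conditions: SeO2 (cat.), t-BuOOH, salicylic acid (cat.), CH2Cl2, rt; then NaBH4, MeOH, 0 °C
Reagents that add atoms: tert-butyl hydroperoxide, CC(C)(C)OO
Why: Riley allylic oxidation: the ene reaction of SeO2 and a [2,3]-sigmatropic shift oxidise the (E)-methyl group of the trisubstituted alkene selectively, so C11 becomes CH2OH with the 9E geometry in place, and NaBH4 returns the over-oxidised part (enal 9) to 10 without reducing the N-methoxy-N-methylamide.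

**Step 5**
Reactants: 10 (3R,6E)-8-hydroxy-N-methoxy-N,3,7-trimethyloct-6-enamide
Product: 11 (3R,6E)-8-bromo-N-methoxy-N,3,7-trimethyloct-6-enamide
Conditions: CBr4, PPh3, CH2Cl2, 0 °C
Reagents that add atoms: carbon tetrabromide, BrC(Br)(Br)Br
Why: Appel reaction: the primary allylic alcohol is activated as an alkoxyphosphonium ion and displaced by bromide at C11 under neutral conditions, without allylic transposition or loss of the E geometry.

**Step 6**
Reactants: 11 (3R,6E)-8-bromo-N-methoxy-N,3,7-trimethyloct-6-enamide; 12 tributyl(vinyl)stannane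
Product: 13 (3R,6E)-N-methoxy-N,3,7-trimethyldeca-6,9-dienamide
Conditions: Pd(PPh3)4 (cat.), THF, 60 °C
Reagents that add atoms: none
Why: Stille allyl–vinyl coupling: zerovalent palladium ionises the allylic bromide, vinyl is transferred from tin, and reductive elimination at the unsubstituted allyl terminus (C11) should give the skipped diene with the 9E alkene retained, under neutral conditions that the amide tolerates where a vinyl Grignard reagent might not.

**Step 7**
Reactants: 13 (3R,6E)-N-methoxy-N,3,7-trimethyldeca-6,9-dienamide; 5 4-bromo-2-(furan-3-ylmethyl)furan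
Product: 15 (3R,6E)-10-[5-(furan-3-ylmethyl)furan-3-yl]-N-methoxy-N,3,7-trimethyldec-6-enamide, via B-alkyl-9-BBN adduct 14 (not isolated)
Conditions: 9-BBN, THF, rt; then 5, Pd(dppf)Cl2 (cat.), aq. K3PO4, DMF, 60 °C
Reagents that add atoms: none
Why: Hydroboration followed by B-alkyl Suzuki–Miyaura coupling: 9-BBN adds only to the monosubstituted C12=C13 alkene with boron at C13, and the phosphate-activated borane couples with the ring A bromide to form the C13–ring A bond, so no lithiated bis-furan is needed.

**Step 8**
Reactants: 15 (3R,6E)-10-[5-(furan-3-ylmethyl)furan-3-yl]-N-methoxy-N,3,7-trimethyldec-6-enamide; 16 1-propynylmagnesium bromide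
Product: 17 (6R,9E)-13-[5-(furan-3-ylmethyl)furan-3-yl]-6,10-dimethyltridec-9-en-2-yn-4-one
Conditions: THF, −20 → 0 °C; then cold 0.5 M HCl
Reagents that add atoms: none
Why: Weinreb ketone synthesis: the alkynyl Grignard reagent adds once to give a magnesium-chelated tetrahedral adduct that collapses to the ynone only on the acidic quench, which also keeps the liberated amine from adding to the ynone.

**Step 9**
Reactants: 17 (6R,9E)-13-[5-(furan-3-ylmethyl)furan-3-yl]-6,10-dimethyltridec-9-en-2-yn-4-one
Product: 18 (4R,6R,9E)-13-[5-(furan-3-ylmethyl)furan-3-yl]-6,10-dimethyltridec-9-en-2-yn-4-ol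
Conditions: Ru[(R,R)-TsDPEN](p-cymene) (cat.), i-PrOH, rt
Reagents that add atoms: none
Why: Noyori asymmetric transfer hydrogenation: the (R,R)-configured ruthenium hydride reduces alkyl alkynyl ketones under catalyst control, the alkynyl group taking the place that an aryl group has in aryl ketones, which should set C4 as R regardless of the remote C6 centre and leave the alkyne, the C9=C10 alkene and the furans untouched.

**Step 10**
Reactants: 18 (4R,6R,9E)-13-[5-(furan-3-ylmethyl)furan-3-yl]-6,10-dimethyltridec-9-en-2-yn-4-ol
Product: 19 (2Z,4R,6R,9E)-13-[5-(furan-3-ylmethyl)furan-3-yl]-6,10-dimethyltrideca-2,9-dien-4-ol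
Conditions: H2 (1 atm), Pd/CaCO3–Pb(OAc)2 (Lindlar catalyst), quinoline, EtOAc, rt
Reagents that add atoms: none
Why: Lindlar semihydrogenation: syn delivery of one equivalent of hydrogen on lead-poisoned palladium converts the alkyne into the (Z)-C2=C3 alkene, and with quinoline present the trisubstituted alkene and the furans should not be reduced.

**Step 11**
Reactants: 19 (2Z,4R,6R,9E)-13-[5-(furan-3-ylmethyl)furan-3-yl]-6,10-dimethyltrideca-2,9-dien-4-ol
Product: 20 (2R,3S,4R,6R,9E)-2,3-epoxy-13-[5-(furan-3-ylmethyl)furan-3-yl]-6,10-dimethyltridec-9-en-4-ol (threo cis-epoxy alcohol)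
Conditions: Ti(OiPr)4 (1 equiv), t-BuOOH (in decane), 4 Å MS, CH2Cl2, −20 → 0 °C
Reagents that add atoms: tert-butyl hydroperoxide, CC(C)(C)OO
Why: The C4 hydroxyl and the hydroperoxide replace isopropoxide ligands on tetravalent titanium, and the activated peroxide oxygen is handed to the neighbouring C2=C3 alkene inside this complex, the closest known reaction being the Ti(OiPr)4/t-BuOOH epoxidation of secondary allylic alcohols (the tartrate-free parent of the Sharpless epoxidation). The oxirane is closed in a single [2+1] event, one oxygen atom bonding to C2 and C3 at the same time and on the same face, so the Z geometry becomes a cis-epoxide. Both new centres, C2 (R) and C3 (S), are controlled by the 4R carbinol: the C1 methyl cis to C4 keeps the C4–H in the alkene plane, since the C5 chain in that position would meet 1,3-allylic strain, and oxygen therefore arrives only on the face carrying the titanium-bound C4–O, which gives the threo isomer. The step needs diastereofacial selectivity, supplied by this allylic strain and by the wide O–C4–C3=C2 dihedral angle that the titanium transition state accepts, and chemoselectivity, supplied by the hydroxyl itself, because only an alkene beside the bound alkoxide is oxidised and the more electron-rich C9=C10 alkene and furan rings A and B, which carry no such handle, should be left alone. Any erythro isomer should be removed at this stage, as after step 12 it would differ from 21 only in its relation to the remote C6 centre.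

**Step 12**
Reactants: 20 (2R,3S,4R,6R,9E)-2,3-epoxy-13-[5-(furan-3-ylmethyl)furan-3-yl]-6,10-dimethyltridec-9-en-4-ol
Product: 21 (2R,3R,6R,9E)-2,3-epoxy-13-[5-(furan-3-ylmethyl)furan-3-yl]-6,10-dimethyltridec-9-en-4-one (cis-epoxy ketone)
Conditions: Dess–Martin periodinane, NaHCO3, CH2Cl2, 0 °C → rt
Reagents that add atoms: none
Why: Dess–Martin oxidation: the periodinane oxidises the secondary C4 carbinol under buffered conditions that leave the cis-epoxide, the alkene and the furans unchanged, so the relay centre is erased while C2 and C3 keep their geometry (the C3 descriptor changes from S to R only through the priority rules).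

**Step 13**
Reactants: 21 (2R,3R,6R,9E)-2,3-epoxy-13-[5-(furan-3-ylmethyl)furan-3-yl]-6,10-dimethyltridec-9-en-4-one
Product: 22 (2S,3S,6R,9E)-2-chloro-13-[5-(furan-3-ylmethyl)furan-3-yl]-3-hydroxy-6,10-dimethyltridec-9-en-4-one (target)
Conditions: CeCl3·7H2O, MeCN, rt
Reagents that add atoms: cerium trichloride heptahydrate, [Ce+3].[Cl-].[Cl-].[Cl-].O.O.O.O.O.O.O
Why: Lewis acid-assisted chloride opening of an α,β-epoxy ketone (chlorohydrin formation): trivalent cerium bound to the ketone and oxirane oxygens activates the ring, and chloride should attack C2 with inversion (giving 2S) because C3, next to the carbonyl, resists positive-charge build-up and its C–O bond lies in the carbonyl plane of the chelate, so C3 keeps its geometry (S by descriptor once chlorine raises the priority of C2).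

**Compound list**
1 | 3-bromofuran | Brc1ccoc1 | starting material
2 | 4-bromofuran-2-carbaldehyde | O=Cc1cc(Br)co1 | starting material
3 | 3-furyllithium | [Li]c1ccoc1 | intermediate
4 | racemic (4-bromofuran-2-yl)(furan-3-yl)methanol | OC(c1cc(Br)co1)c1ccoc1 | intermediate
5 | 4-bromo-2-(furan-3-ylmethyl)furan | Brc1coc(Cc2ccoc2)c1 | intermediate
6 | (3R)-3,7-dimethyloct-6-enoic acid, (R)-citronellic acid | CC(C)=CCC[C@@H](C)CC(=O)O | starting material
7 | (3R)-1-(imidazol-1-yl)-3,7-dimethyloct-6-en-1-one (acyl imidazolide) | CC(C)=CCC[C@@H](C)CC(=O)n1ccnc1 | intermediate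
8 | (3R)-N-methoxy-N,3,7-trimethyloct-6-enamide | CC(C)=CCC[C@@H](C)CC(=O)N(C)OC | intermediate
9 | (3R,6E)-N-methoxy-N,3,7-trimethyl-8-oxooct-6-enamide (enal) | O=C/C(C)=C/CC[C@@H](C)CC(=O)N(C)OC | intermediate
10 | (3R,6E)-8-hydroxy-N-methoxy-N,3,7-trimethyloct-6-enamide | OC/C(C)=C/CC[C@@H](C)CC(=O)N(C)OC | intermediate
11 | (3R,6E)-8-bromo-N-methoxy-N,3,7-trimethyloct-6-enamide | BrC/C(C)=C/CC[C@@H](C)CC(=O)N(C)OC | intermediate
12 | tributyl(vinyl)stannane | C=C[Sn](CCCC)(CCCC)CCCC | starting material
13 | (3R,6E)-N-methoxy-N,3,7-trimethyldeca-6,9-dienamide | C=CC/C(C)=C/CC[C@@H](C)CC(=O)N(C)OC | intermediate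
14 | (3R,6E)-10-(9-borabicyclo[3.3.1]nonan-9-yl)-N-methoxy-N,3,7-trimethyldec-6-enamide | C/C(=C\CC[C@@H](C)CC(=O)N(C)OC)CCCB1C2CCCC1CCC2 | intermediate
15 | (3R,6E)-10-[5-(furan-3-ylmethyl)furan-3-yl]-N-methoxy-N,3,7-trimethyldec-6-enamide | C/C(=C\CC[C@@H](C)CC(=O)N(C)OC)CCCc1coc(Cc2ccoc2)c1 | intermediate
16 | 1-propynylmagnesium bromide | CC#C[Mg]Br | starting material
17 | (6R,9E)-13-[5-(furan-3-ylmethyl)furan-3-yl]-6,10-dimethyltridec-9-en-2-yn-4-one | C/C(=C\CC[C@@H](C)CC(=O)C#CC)CCCc1coc(Cc2ccoc2)c1 | intermediate
18 | (4R,6R,9E)-13-[5-(furan-3-ylmethyl)furan-3-yl]-6,10-dimethyltridec-9-en-2-yn-4-ol | C/C(=C\CC[C@@H](C)C[C@@H](O)C#CC)CCCc1coc(Cc2ccoc2)c1 | intermediate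
19 | (2Z,4R,6R,9E)-13-[5-(furan-3-ylmethyl)furan-3-yl]-6,10-dimethyltrideca-2,9-dien-4-ol | C/C(=C\CC[C@@H](C)C[C@@H](O)/C=C\C)CCCc1coc(Cc2ccoc2)c1 | intermediate
20 | (2R,3S,4R,6R,9E)-2,3-epoxy-13-[5-(furan-3-ylmethyl)furan-3-yl]-6,10-dimethyltridec-9-en-4-ol | C/C(=C\CC[C@@H](C)C[C@@H](O)[C@@H]1O[C@@H]1C)CCCc1coc(Cc2ccoc2)c1 | intermediate
21 | (2R,3R,6R,9E)-2,3-epoxy-13-[5-(furan-3-ylmethyl)furan-3-yl]-6,10-dimethyltridec-9-en-4-one | C/C(=C\CC[C@@H](C)CC(=O)[C@@H]1O[C@@H]1C)CCCc1coc(Cc2ccoc2)c1 | intermediate
22 | (2S,3S,6R,9E)-2-chloro-13-[5-(furan-3-ylmethyl)furan-3-yl]-3-hydroxy-6,10-dimethyltridec-9-en-4-one | C/C(=C\CC[C@@H](C)CC(=O)[C@H](O)[C@H](C)Cl)CCCc1coc(Cc2ccoc2)c1 | target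

**Totals and risks**
Total step count: 13. Longest linear sequence: 11 steps (steps 3 to 13, from 6).

Steps most likely to fail:

1. Step 11: insufficient facial discrimination (erythro epoxide forming alongside the threo isomer) or sluggish oxygen transfer to the hindered Z-alkene. The fallback sets out from 19 and comes back at 20, moving stereocontrol from the substrate to the catalyst. It is a vanadium-catalysed asymmetric epoxidation with VO(OiPr)3, a C2-symmetric chiral bishydroxamic acid ligand and cumene hydroperoxide in toluene at 0 °C, using the ligand enantiomer whose own face preference for Z-allylic alcohols is matched to the 4R carbinol. The oxidation is still hydroxyl-bound, so the C9=C10 alkene and the furans should remain untouched. No new compound is made (F0).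

2. Step 13: chloride attacking C3 instead of C2, or loss of HCl from the β-chloro ketone once formed. The fallback sets out from 20 and introduces chlorine while C4 is still a carbinol. ClTi(OiPr)3 in CH2Cl2 at 0 °C binds the C4 oxygen and delivers chloride to the distal C2 with inversion (titanium-mediated opening of a 2,3-epoxy alcohol). This gives (2S,3S,4R,6R,9E)-2-chloro-13-[5-(furan-3-ylmethyl)furan-3-yl]-6,10-dimethyltridec-9-ene-3,4-diol F1. A Parikh–Doering mono-oxidation (SO3·pyridine, DMSO, i-Pr2NEt, 0 °C, one equivalent) should then take the C4 hydroxyl, which is the less hindered one and is not deactivated by a neighbouring chlorine, and comes back to the route at 22.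

3. Step 2: cationic oligomerisation, the bis-furyl carbenium ion alkylating a free furan position faster than the silane reduces it. The fallback sets out from 4 and removes the oxygen by a radical pathway (Barton–McCombie deoxygenation). NaH, CS2 and MeI in THF give racemic O-[(4-bromofuran-2-yl)(furan-3-yl)methyl] S-methyl carbonodithioate F2. Bu3SnH with AIBN in toluene at 80 °C then cleaves the C–O bond through the doubly heteroaryl-stabilised radical and comes back at 5. Abstraction of the ring-bound bromine is much slower than addition of the stannyl radical to the thiocarbonyl group.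

**Further compounds**
F0 | step 11 | none | none
F1 | step 13 | (2S,3S,4R,6R,9E)-2-chloro-13-[5-(furan-3-ylmethyl)furan-3-yl]-6,10-dimethyltridec-9-ene-3,4-diol | C/C(=C\CC[C@@H](C)C[C@@H](O)[C@H](O)[C@H](C)Cl)CCCc1coc(Cc2ccoc2)c1
F2 | step 2 | racemic O-[(4-bromofuran-2-yl)(furan-3-yl)methyl] S-methyl carbonodithioate | CSC(=S)OC(c1cc(Br)co1)c1ccoc1
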